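- Two questions stand for this flask: which species holds the most of the Z charged at 2.5 min, and how large that share is.

the same everywhere: Z 0.10 M; E 12 mM (held)

| flask | G | remark | time |
|---|---|---|---|
| amber | 18 mM | run made earlier |  |
| flask | 12 mM |  | 2.5 min |

amber run (percent of the Z charged)

| time / s | L / % | Z / % | X / % |
|---|---|---|---|
| 10.0 | 4.2 | 96.3 | 0 |
| 15.0 | 5.8 | 94.5 | 0.2 |
| 25.0 | 10.0 | 90.0 | 0.4 |
| 30.0 | 11.6 | 88.5 | 0 |

(scatter of a reading: 0.5 percentage points)

- at the start none of J is dissolved
- what was read earlier has a scatter of 0.5 percentage points, one standard deviation
- on the list of suspects stand: E <-> J; Z + J + G -> G + L; L -> X; 2 G -> Q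
- no earlier run changes the charge of G; that part of a forecast is a guess

- the largest share of what was charged as Z, at 2.5 min belongs to (X / Z / L)
- the largest share itself, whichever of these holds it, in percent of the Z charged

- Z is the substrate, L the product, G the catalyst, and J the dissolved form of the gas E.
- Each L costs one J, and the Z charged (0.10 M) is more than the 12 mM of J that saturation holds, so J has to keep arriving from E.
- I write the balance of J: its change equals what enters from E minus what L formation uses.
- The amber run makes L along a nearly straight line. From its last reading I get 0.387 mM s⁻¹, and I call this the feed f, the rate at which J enters and is used.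
- If L keeps following f in the new flask, then L reaches 58.0% at 2.5 min, and Z keeps about 42.0%. X has stayed near the scatter in the amber run, so I neglect it and commit to L.
- The weak link is G, since no run varies it.
- I reforge it from the start of the amber run, where J begins at none. A lag is what J building up from nothing looks like, yet f gives 3.87% at 10.0 s and the reading is 4.2%. So I take the entry of J as the rate-limiting step, and I expect 12 mM of G to keep pace.
- The forecast gives Z at 69%, with the words “If the rate is first order in G”; my reckoning gives L at 58.0%.
- The flask gives L at 56.0%, with Z at 42.6%. Changing G alone from the amber charge to this flask's charge leaves L at 11.7% at the amber run's last reading time, against 12.0% before the change. Used again at 1.25 min, f gives 29.0% for this flask, and it holds 29.2% of L.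

    E ⇌ J, rate k1*(csat - [J]) (kL = 0.0360 s⁻¹)
    Z + J + G → G + L (k = 700 M⁻² s⁻¹)
    L → X (k = 3.40 × 10⁻⁴ s⁻¹)
    2 G → Q (k = 0.250 M⁻¹ s⁻¹)

- In a neighbour flask, Z is raised to 0.25 M, with the rest as in this flask. The same f gives L at 23.2% of that larger charge, so Z should hold the most there.
- Computed, that neighbour flask has L at 24.4% and Z at 75.0%, and the largest share belongs to Z.

The earlier runs and the new flask are simulated for substances that don't exist; scatter was added.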